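## Retrosynthetic overview
1. C5=CBr2 comes from Ramirez (Wittig-type) dibromomethylenation of (R)-bromo(1-acetoxybutyl)maleic anhydride, at the C=O flanked by Br.
2. The anhydride comes from 3-bromo-4-(1-acetoxybutyl)furan by singlet-oxygen [4+2]/Kornblum–DeLaMare fragmentation, then lactol oxidation. The ring atoms stay in place.
3. The furan is the only ring and is made first. 4-Phenyloxazole and (R)-1-bromohex-1-yn-3-yl acetate undergo Diels–Alder/retro-Diels–Alder (loss of PhCN), which fixes Br and the side chain on adjacent carbons.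
4. The bromoalkyne comes from purchased (R)-hex-1-yn-3-ol by O-acetylation and C(sp)–H bromination. The carbinol centre is never touched.

Assumption: (R)-hex-1-yn-3-ol (≥98% ee) and 4-phenyloxazole are bought as catalogue items; the target centre is R (O > ring C3 > propyl > H), the same spatial arrangement as in 1.

## Route

Step 1
Reactants: 1 (R)-hex-1-yn-3-ol
Product: 2 (R)-hex-1-yn-3-yl acetate
Conditions: Ac2O, Et3N, DMAP (cat.), CH2Cl2, 0 °C → rt
Reagents that add atoms: acetic anhydride, CC(=O)OC(C)=O
Why: DMAP-catalysed O-acylation breaks only the O–H bond, so the purchased R centre is retained and the final acetate is in place from the start.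

Step 2
Reactants: 2 (R)-hex-1-yn-3-yl acetate
Product: 3 (R)-1-bromohex-1-yn-3-yl acetate
Conditions: NBS, AgNO3 (10 mol%), acetone, rt, dark
Reagents that add atoms: N-bromosuccinimide, O=C1CCC(=O)N1Br
Why: Ag(I)-catalysed electrophilic bromination of the terminal alkyne (Hofmeister conditions) runs through the silver acetylide under neutral conditions and leaves the propargylic acetate and its stereocentre untouched.

Step 3
Reactants: 3 (R)-1-bromohex-1-yn-3-yl acetate; 4 4-phenyloxazole
Product: 6 (R)-1-(4-bromofuran-3-yl)butyl acetate, via oxazole-alkyne cycloadduct 5 (not isolated)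
Conditions: 4 (3 equiv), BHT (cat.), o-dichlorobenzene, sealed tube, 180 °C, 24 h
Reagents that add atoms: none
Why: The oxazole–alkyne Diels–Alder cycloaddition followed by retro-Diels–Alder loss of benzonitrile builds the furan with Br and side chain on adjacent β-carbons; the oxazole carries H at both C2 and C5, so either orientation gives the same furan, and the stereocentre is a spectator.

Step 4
Reactants: 6 (R)-1-(4-bromofuran-3-yl)butyl acetate
Product: 8 (1R)-1-(4-bromo-2-hydroxy-5-oxo-2,5-dihydrofuran-3-yl)butyl acetate, via furan endoperoxide 7 (not isolated)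
Conditions: O2, hν (visible), TPP (cat.), i-Pr2NEt, CH2Cl2, −78 °C → rt
Reagents that add atoms: oxygen, O=O
Why: The [4+2] cycloaddition of singlet oxygen to the furan diene is followed by amine-induced Kornblum–DeLaMare fragmentation at the more acidic, less hindered bridgehead C–H next to C–Br; the new lactol centre (an epimer mixture) and the regiochemistry are inconsequential because both α-carbons become C=O in step 5.

Step 5
Reactants: 8 (1R)-1-(4-bromo-2-hydroxy-5-oxo-2,5-dihydrofuran-3-yl)butyl acetate
Product: 9 (R)-1-(4-bromo-2,5-dioxo-2,5-dihydrofuran-3-yl)butyl acetate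
Conditions: Dess–Martin periodinane, CH2Cl2, rt
Reagents that add atoms: none
Why: Hypervalent-iodine oxidation of the lactol C–H gives the disubstituted maleic anhydride under non-basic conditions, so the acetate, the vinyl bromide and the vinylogously acidic C1'–H stereocentre survive.

Step 6
Reactants: 9 (R)-1-(4-bromo-2,5-dioxo-2,5-dihydrofuran-3-yl)butyl acetate
Product: 11 (R)-1-[4-bromo-5-(dibromomethylidene)-2-oxo-2,5-dihydrofuran-3-yl]butyl acetate, via spiro-oxaphosphetane 10 (not isolated)
Conditions: CBr4 (1.6 equiv), PPh3 (3.0 equiv), CH2Cl2, 0 °C, 30 min (ylide preformed, no free PPh3); then 9, 0 °C → rt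
Reagents that add atoms: carbon tetrabromide, BrC(Br)(Br)Br
Why: Ramirez (Wittig-type) olefination takes the anhydride carbonyl that is inductively activated by the adjacent Br and far less hindered than the one next to the branched CH(OAc)Pr group; the enol-lactone product is much less electrophilic, so mono-olefination results, =CBr2 has no E/Z issue, and the base-free medium leaves the R centre intact.

## Compound list
1 | (R)-hex-1-yn-3-ol | CCC[C@@H](O)C#C | starting material
2 | (R)-hex-1-yn-3-yl acetate | CCC[C@@H](OC(C)=O)C#C | intermediate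
3 | (R)-1-bromohex-1-yn-3-yl acetate | CCC[C@@H](OC(C)=O)C#CBr | intermediate
4 | 4-phenyloxazole | c1ccc(cc1)-c1cocn1 | starting material
5 | (1R)-1-(6-bromo-3-phenyl-7-oxa-2-azabicyclo[2.2.1]hepta-2,5-dien-5-yl)butyl acetate (bridgehead epimers, not isolated) | CCC[C@@H](OC(C)=O)C1=C(Br)C2OC1C(c3ccccc3)=N2 | intermediate
6 | (R)-1-(4-bromofuran-3-yl)butyl acetate | CCC[C@@H](OC(C)=O)c1cocc1Br | intermediate
7 | (1R)-1-(6-bromo-2,3,7-trioxabicyclo[2.2.1]hept-5-en-5-yl)butyl acetate (bridgehead epimers, not isolated) | CCC[C@@H](OC(C)=O)C1=C(Br)C2OOC1O2 | intermediate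
8 | (1R)-1-(4-bromo-2-hydroxy-5-oxo-2,5-dihydrofuran-3-yl)butyl acetate (lactol epimers) | CCC[C@@H](OC(C)=O)C1=C(Br)C(=O)OC1O | intermediate
9 | (R)-1-(4-bromo-2,5-dioxo-2,5-dihydrofuran-3-yl)butyl acetate | CCC[C@@H](OC(C)=O)C1=C(Br)C(=O)OC1=O | intermediate
10 | spiro-1,2-oxaphosphetane from addition of Ph3P=CBr2 to the C=O next to C–Br of 9 (spiro epimers, not isolated) | CCC[C@@H](OC(C)=O)C1=C(Br)C2(OC1=O)OP(c3ccccc3)(c3ccccc3)(c3ccccc3)C2(Br)Br | intermediate
11 | (R)-1-[4-bromo-5-(dibromomethylidene)-2-oxo-2,5-dihydrofuran-3-yl]butyl acetate (CNP0230107.1) | CCC[C@@H](OC(C)=O)C1=C(Br)C(=C(Br)Br)OC1=O | target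

## Step count and risks
Total step count: 6. Longest linear sequence: 6 (1 → 2 → 3 → 6 → 8 → 9 → 11).

**Step 3.** The bromoalkyne may decompose at 180 °C before it cycloadds. The fallback sets out from 1 and comes back at 6. It carries tin instead of bromine through the cycloaddition.
- Double deprotonation of 1 (n-BuLi 2.1 equiv, THF, −78 °C) and C-stannylation with Bu3SnCl gives (R)-1-(tributylstannyl)hex-1-yn-3-ol F1.
- Acetylation (Ac2O, Et3N, DMAP) gives (R)-1-(tributylstannyl)hex-1-yn-3-yl acetate F2.
- Stannylalkynes are thermally robust partners for 4 (neat, 185 °C). They give, through the bicyclic stannyl cycloadduct F3, (R)-1-[4-(tributylstannyl)furan-3-yl]butyl acetate F4.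
- Ipso-bromodestannylation (Br2 1.0 equiv, CH2Cl2, −78 °C) delivers 6.

**Step 6.** There is no close precedent for Ramirez olefination of a bromomaleic anhydride, so the regiochemistry and phosphine side reactions at the bromo-enedione are open questions. The fallback sets out from 9 and comes back at 11. It replaces olefination by addition and dehydration.
- LiCHBr2 (CH2Br2, LDA, THF, −95 °C, 1.05 equiv) adds to the same less hindered, Br-activated carbonyl. At this temperature the anhydride far outcompetes the acetate.
- The product is the lactol (1R)-1-[4-bromo-5-(dibromomethyl)-5-hydroxy-2-oxo-2,5-dihydrofuran-3-yl]butyl acetate F5.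
- P2O5 (CH2Cl2, reflux) dehydrates this lactol to 11, as in the classical fimbrolide endgame.

**Step 4.** The bromine-deactivated furan may react sluggishly with singlet oxygen, or the peroxide may fragment messily. The fallback sets out from 6 and comes back at 9, bypassing 8. It uses an ionic oxidation.
- Clauson-Kaas oxidative methoxylation (Br2, MeOH, Na2CO3, −40 °C) gives (1R)-1-(4-bromo-2,5-dimethoxy-2,5-dihydrofuran-3-yl)butyl acetate F6.
- Jones reagent (acetone, 0 °C) hydrolyses both acetal carbons and oxidises them to the diacid level. The diacid closes spontaneously to anhydride 9.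

## Further compounds
F1 | step 3 | (R)-1-(tributylstannyl)hex-1-yn-3-ol | CCC[C@@H](O)C#C[Sn](CCCC)(CCCC)CCCC
F2 | step 3 | (R)-1-(tributylstannyl)hex-1-yn-3-yl acetate | CCC[C@@H](OC(C)=O)C#C[Sn](CCCC)(CCCC)CCCC
F3 | step 3 | (1R)-1-[3-phenyl-6-(tributylstannyl)-7-oxa-2-azabicyclo[2.2.1]hepta-2,5-dien-5-yl]butyl acetate | CCC[C@@H](OC(C)=O)C1=C([Sn](CCCC)(CCCC)CCCC)C2OC1C(c3ccccc3)=N2
F4 | step 3 | (R)-1-[4-(tributylstannyl)furan-3-yl]butyl acetate | CCC[C@@H](OC(C)=O)c1cocc1[Sn](CCCC)(CCCC)CCCC
F5 | step 6 | (1R)-1-[4-bromo-5-(dibromomethyl)-5-hydroxy-2-oxo-2,5-dihydrofuran-3-yl]butyl acetate | CCC[C@@H](OC(C)=O)C1=C(Br)C(O)(C(Br)Br)OC1=O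
F6 | step 4 | (1R)-1-(4-bromo-2,5-dimethoxy-2,5-dihydrofuran-3-yl)butyl acetate | CCC[C@@H](OC(C)=O)C1=C(Br)C(OC)OC1OC
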